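**Retrosynthetic overview**

1. Feature: ring B with its pyranone (C1, O2, C3, C4, C4a to C8a; 6-OMe, 3-pentyl) and ring A (C1 carboxyl, C2 and C4 hydroxyls, C6 2-oxoheptyl) are the same C14 tetraketide, once closed and once open at C1–O2, joined by an ether oxygen from ring B C8 to ring A C5.
2. Last skeletal disconnection: the ring A C5–O bond, made by Ullmann coupling of a ring A C5 iodide (phenols and acid benzylated, ketone ketalised) with the 8-OH of the 6-O-methylated isocoumarin; both partners come from 6,8-dihydroxy-3-pentylisocoumarin (olivetonide).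
3. Olivetonide is disconnected at C1–O2 (enol lactonisation) and C8a–C4a (aldol) to a 3,5,7,9-tetraoxotetradecanoate whose C9 ketone is masked as a dioxolane.
4. That chain is cut at C6–C7: acylation of the trianion of methyl 3,5-dioxohexanoate by ketalised methyl 3-oxooctanoate.
5. Ring order: ring B (carbocycle) first, then the pyranone in the same flask; ring A is this bicycle reopened by hydroxide.

Key step: step 4

Remark: ring A is numbered as a 2,4-dihydroxy-6-alkylbenzoic acid (C5 is the ether position, identical with C5 of the isocoumarin), and the chain is numbered C1 (ester) to C14. The target has no stereocentre, so no step needs stereocontrol. The iodide is chosen at ring A C5 because it enters copper catalysis more readily than the bromide.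

**Route**

Step 1
Reactants: 1 methyl 3-oxooctanoate; 2 ethylene glycol
Product: 3 methyl 2-(2-pentyl-1,3-dioxolan-2-yl)acetate
Conditions: p-TsOH (cat.), benzene, reflux, Dean–Stark
Reagents that add atoms: none
Why: Acid-catalysed ketalisation of the ketone of a beta-keto ester with azeotropic removal of water is a standard reaction and leaves the ester untouched.

Step 2
Reactants: 4 4-hydroxy-6-methyl-2H-pyran-2-one
Product: 5 methyl 3,5-dioxohexanoate
Conditions: Mg(OMe)2 (2 equiv), MeOH, reflux; then cold 2 M HCl
Reagents that add atoms: methanol (delivered as Mg(OMe)2), CO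
Why: Methanolysis of the enol lactone by acyl–oxygen cleavage is a known opening of this pyranone, and the magnesium chelate of the diketo ester prevents reclosure and Claisen side reactions.

Step 3
Reactants: 5 methyl 3,5-dioxohexanoate; 3 methyl 2-(2-pentyl-1,3-dioxolan-2-yl)acetate
Product: 6 methyl 3,5,7-trioxo-8-(2-pentyl-1,3-dioxolan-2-yl)octanoate
Conditions: LiN(i-Pr)2 (3.1 equiv per 5), THF, 0 °C; then 3 (0.5 equiv), 0 °C to rt; cold dilute HCl to pH 5
Reagents that add atoms: none
Why: Polyanion Claisen acylation, in which the last-formed terminal C6 carbanion of the trianion is the most nucleophilic site and attacks the ester of 3 (bond C6–C7); the trianion is used in excess because the product consumes one equivalent of base, and ketal-protected beta-keto esters are established acyl donors for such polyanions.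

Step 4
Reactants: 6 methyl 3,5,7-trioxo-8-(2-pentyl-1,3-dioxolan-2-yl)octanoate
Product: 9 6,8-dihydroxy-3-pentylisocoumarin (olivetonide), via resorcylate ketal 7 (not isolated), via keto ester 8 (not isolated)
Conditions: 1 M aq. KOH, N2, rt; then conc. HCl to pH 1, 60 °C, same flask
Reagents that add atoms: water, O
Why: In aqueous hydroxide the chain is fully enolised and the C2 carbanion of the beta-keto ester terminus adds to the C7 ketone (intramolecular aldol, bond C8a–C4a), after which two dehydrations aromatise ring B to the resorcylate 7. Acidification then hydrolyses the dioxolane, and the enol oxygen of the freed C9 ketone attacks the ester, which the hydrogen-bonded ortho hydroxyl activates (bond C1–O2, methanol lost), to give the pyranone. The closest known reactions are the biomimetic aldol cyclisation of 3,5,7-triketo esters to beta-resorcylates and the acid lactonisation of 2-(2-oxoalkyl)resorcylates to 6,8-dihydroxy-3-alkylisocoumarins. Ring B closes in a 6-(enolendo)-exo-trig mode and the pyranone in a 6-exo-trig mode. No stereocentre is formed. The step needs the C2-to-C7 aldol to beat the C6-to-C1 Claisen closure, which aqueous KOH without a chelating divalent cation should secure because the ketone is the better electrophile there, while the C9 dioxolane removes the C4-to-C9 and C10-to-C5 aldols and the C10-to-C1 Claisen closure to a naphthalene and leaves C8 too weakly acidic to compete.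

Step 5
Reactants: 9 6,8-dihydroxy-3-pentylisocoumarin
Product: 10 8-hydroxy-6-methoxy-3-pentylisocoumarin
Conditions: MeI (1.05 equiv), K2CO3 (1.1 equiv), acetone, rt
Reagents that add atoms: iodomethane, CI
Why: Williamson methylation with one equivalent of base should select the 6-OH, because the 8-OH is held in a hydrogen bond to the lactone carbonyl and is less acidic and less nucleophilic.

Step 6
Reactants: 9 6,8-dihydroxy-3-pentylisocoumarin
Product: 11 6,8-bis(benzyloxy)-3-pentylisocoumarin
Conditions: BnBr (2.5 equiv), K2CO3 (3 equiv), DMF, 70 °C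
Reagents that add atoms: benzyl bromide, BrCc1ccccc1
Why: Exhaustive Williamson benzylation, in which excess halide and heat in DMF also alkylate the chelated 8-OH while anhydrous carbonate leaves the lactone closed.

Step 7
Reactants: 11 6,8-bis(benzyloxy)-3-pentylisocoumarin
Product: 12 2,4-bis(benzyloxy)-6-(2-oxoheptyl)benzoic acid
Conditions: 2 M aq. KOH, EtOH, 70 °C; then 1 M HCl to pH 3, 0 °C
Reagents that add atoms: water (delivered as hydroxide from KOH), O
Why: Saponification of the enol lactone is irreversible in base because the carboxylate is no electrophile and the enolate leaving group becomes the ketone; ether-protected 2-carboxybenzyl ketones are an isolable class and cold acidification avoids reclosure.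

Step 8
Reactants: 12 2,4-bis(benzyloxy)-6-(2-oxoheptyl)benzoic acid
Product: 13 benzyl 2,4-bis(benzyloxy)-6-(2-oxoheptyl)benzoate
Conditions: BnBr (1.2 equiv), KHCO3 (1.5 equiv), DMF, rt
Reagents that add atoms: benzyl bromide, BrCc1ccccc1
Why: Carboxylate O-alkylation (SN2 at the benzylic carbon) is insensitive to the shielding of the carboxyl group, and hydrogen carbonate is too weak to enolise the ketone, so neither C-benzylation nor closure onto the new ester should occur.

Step 9
Reactants: 13 benzyl 2,4-bis(benzyloxy)-6-(2-oxoheptyl)benzoate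
Product: 14 benzyl 2,4-bis(benzyloxy)-6-[(2-pentyl-1,3-dioxolan-2-yl)methyl]benzoate
Conditions: Me3SiOCH2CH2OSiMe3 (3 equiv), Me3SiOTf (0.1 equiv), CH2Cl2, −78 to −20 °C; pyridine quench
Reagents that add atoms: 1,2-bis(trimethylsilyloxy)ethane, C[Si](C)(C)OCCO[Si](C)(C)C
Why: Noyori ketalisation runs at low temperature without protic acid or heat, so the unhindered dialkyl ketone should be masked faster than its enol can attack the shielded, electron-rich benzoate.

Step 10
Reactants: 14 benzyl 2,4-bis(benzyloxy)-6-[(2-pentyl-1,3-dioxolan-2-yl)methyl]benzoate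
Product: 15 benzyl 4,6-bis(benzyloxy)-3-iodo-2-[(2-pentyl-1,3-dioxolan-2-yl)methyl]benzoate (iodine at ring A C5)
Conditions: N-iodosuccinimide (1.1 equiv), CF3CO2H (0.2 equiv), dry MeCN, 0 °C to rt, dark
Reagents that add atoms: N-iodosuccinimide, O=C1CCC(=O)N1I
Why: Electrophilic aromatic iodination should go to C5, which is ortho to the 4-benzyloxy and para to the 2-benzyloxy group, rather than to C3 between two benzyloxy groups, the pattern by which 3,5-dialkoxy-alkylbenzenes are halogenated next to the alkyl group; dry conditions with catalytic acid spare the dioxolane.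

Step 11
Reactants: 15 benzyl 4,6-bis(benzyloxy)-3-iodo-2-[(2-pentyl-1,3-dioxolan-2-yl)methyl]benzoate; 10 8-hydroxy-6-methoxy-3-pentylisocoumarin
Product: 16 benzyl 4,6-bis(benzyloxy)-3-[(6-methoxy-1-oxo-3-pentyl-1H-isochromen-8-yl)oxy]-2-[(2-pentyl-1,3-dioxolan-2-yl)methyl]benzoate
Conditions: CuI (0.2 equiv), picolinic acid (0.4 equiv), K3PO4 (2 equiv), 4 Å sieves, DMSO, 100 °C, Ar; 10 (1.3 equiv)
Reagents that add atoms: none
Why: Ullmann diaryl ether synthesis in which the phenoxide of 10 replaces iodide at ring A C5 on monovalent copper, with a ligand developed for ortho-substituted partners; the ketal blocks enolate chemistry of the side chain and dry phosphate spares the benzyl ester and the lactone.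

Step 12
Reactants: 16 benzyl 4,6-bis(benzyloxy)-3-[(6-methoxy-1-oxo-3-pentyl-1H-isochromen-8-yl)oxy]-2-[(2-pentyl-1,3-dioxolan-2-yl)methyl]benzoate
Product: 17 benzyl 4,6-bis(benzyloxy)-3-[(6-methoxy-1-oxo-3-pentyl-1H-isochromen-8-yl)oxy]-2-(2-oxoheptyl)benzoate
Conditions: 1 M aq. HCl, THF, rt
Reagents that add atoms: water, O
Why: Acid hydrolysis of the dioxolane; in dilute aqueous acid at room temperature the enol of the freed ketone should not attack the shielded benzyl ester, and the ring B lactone, the aryl ethers and the benzyl groups are stable.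

Step 13
Reactants: 17 benzyl 4,6-bis(benzyloxy)-3-[(6-methoxy-1-oxo-3-pentyl-1H-isochromen-8-yl)oxy]-2-(2-oxoheptyl)benzoate
Product: 18 beta-collatolic acid, 4,6-dihydroxy-3-[(6-methoxy-1-oxo-3-pentyl-1H-isochromen-8-yl)oxy]-2-(2-oxoheptyl)benzoic acid
Conditions: H2 (1 atm), 10% Pd/C, EtOAc, rt, stopped after 3 equiv H2
Reagents that add atoms: none
Why: Hydrogenolysis of one benzyl ester and two aryl benzyl ethers over Pd/C should be much faster than saturation of the C3–C4 double bond of the isocoumarin, and the neutral medium leaves the ring A keto acid open, since it lactonises only under acid or dehydration.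

**Compound list**

1 | methyl 3-oxooctanoate | CCCCCC(=O)CC(=O)OC | starting material
2 | ethylene glycol | OCCO | starting material
3 | methyl 2-(2-pentyl-1,3-dioxolan-2-yl)acetate | CCCCCC1(CC(=O)OC)OCCO1 | intermediate
4 | 4-hydroxy-6-methyl-2H-pyran-2-one | Cc1cc(O)cc(=O)o1 | starting material
5 | methyl 3,5-dioxohexanoate | CC(=O)CC(=O)CC(=O)OC | intermediate
6 | methyl 3,5,7-trioxo-8-(2-pentyl-1,3-dioxolan-2-yl)octanoate | CCCCCC1(CC(=O)CC(=O)CC(=O)CC(=O)OC)OCCO1 | intermediate
7 | methyl 2,4-dihydroxy-6-[(2-pentyl-1,3-dioxolan-2-yl)methyl]benzoate (resorcylate ketal, not isolated) | CCCCCC1(Cc2cc(O)cc(O)c2C(=O)OC)OCCO1 | intermediate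
8 | methyl 2,4-dihydroxy-6-(2-oxoheptyl)benzoate (keto ester, not isolated) | CCCCCC(=O)Cc1cc(O)cc(O)c1C(=O)OC | intermediate
9 | 6,8-dihydroxy-3-pentylisocoumarin (olivetonide) | CCCCCc1cc2cc(O)cc(O)c2c(=O)o1 | intermediate
10 | 8-hydroxy-6-methoxy-3-pentylisocoumarin | CCCCCc1cc2cc(OC)cc(O)c2c(=O)o1 | intermediate
11 | 6,8-bis(benzyloxy)-3-pentylisocoumarin | CCCCCc1cc2cc(OCc3ccccc3)cc(OCc3ccccc3)c2c(=O)o1 | intermediate
12 | 2,4-bis(benzyloxy)-6-(2-oxoheptyl)benzoic acid | CCCCCC(=O)Cc1cc(OCc2ccccc2)cc(OCc2ccccc2)c1C(=O)O | intermediate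
13 | benzyl 2,4-bis(benzyloxy)-6-(2-oxoheptyl)benzoate | CCCCCC(=O)Cc1cc(OCc2ccccc2)cc(OCc2ccccc2)c1C(=O)OCc1ccccc1 | intermediate
14 | benzyl 2,4-bis(benzyloxy)-6-[(2-pentyl-1,3-dioxolan-2-yl)methyl]benzoate | CCCCCC1(Cc2cc(OCc3ccccc3)cc(OCc3ccccc3)c2C(=O)OCc2ccccc2)OCCO1 | intermediate
15 | benzyl 4,6-bis(benzyloxy)-3-iodo-2-[(2-pentyl-1,3-dioxolan-2-yl)methyl]benzoate | CCCCCC1(Cc2c(I)c(OCc3ccccc3)cc(OCc3ccccc3)c2C(=O)OCc2ccccc2)OCCO1 | intermediate
16 | benzyl 4,6-bis(benzyloxy)-3-[(6-methoxy-1-oxo-3-pentyl-1H-isochromen-8-yl)oxy]-2-[(2-pentyl-1,3-dioxolan-2-yl)methyl]benzoate | CCCCCC1(Cc2c(Oc3cc(OC)cc4cc(CCCCC)oc(=O)c34)c(OCc3ccccc3)cc(OCc3ccccc3)c2C(=O)OCc2ccccc2)OCCO1 | intermediate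
17 | benzyl 4,6-bis(benzyloxy)-3-[(6-methoxy-1-oxo-3-pentyl-1H-isochromen-8-yl)oxy]-2-(2-oxoheptyl)benzoate | CCCCCC(=O)Cc1c(Oc2cc(OC)cc3cc(CCCCC)oc(=O)c23)c(OCc2ccccc2)cc(OCc2ccccc2)c1C(=O)OCc1ccccc1 | intermediate
18 | beta-collatolic acid | CCCCCC(=O)Cc1c(Oc2cc(OC)cc3cc(CCCCC)oc(=O)c23)c(O)cc(O)c1C(=O)O | target

**Count and risks**

Total step count: 13. Longest linear sequence: 11 steps (step 1 or 2, then 3, 4, 6, 7, 8, 9, 10, 11, 12, 13).

Steps most likely to fail:

1. Step 11. The di-ortho-substituted, electron-rich iodide may enter the copper cycle too slowly, and the chelated phenoxide of 10 is a weak nucleophile, so protodeiodination of 15 and slow decay of the phenoxide could win. The fallback reverses the polarity of the coupling and uses palladium; it sets out from 15 and 10 and returns at 16. Compound 15 is borylated (B2pin2, Pd(OAc)2, SPhos, KOAc, dioxane, 90 °C; Miyaura borylation) to benzyl 4,6-bis(benzyloxy)-2-[(2-pentyl-1,3-dioxolan-2-yl)methyl]-3-(4,4,5,5-tetramethyl-1,3,2-dioxaborolan-2-yl)benzoate F1. Oxidation (NaBO3·4H2O, THF–H2O, rt) gives the ring A phenol benzyl 4,6-bis(benzyloxy)-3-hydroxy-2-[(2-pentyl-1,3-dioxolan-2-yl)methyl]benzoate F2. Compound 10 is converted with Tf2O and pyridine (CH2Cl2, 0 °C) into 6-methoxy-1-oxo-3-pentyl-1H-isochromen-8-yl trifluoromethanesulfonate F3. F2 and F3 are then joined by palladium-catalysed C–O cross-coupling of the Buchwald–Hartwig type (Pd(OAc)2, t-BuXPhos, K3PO4, toluene, 100 °C) to give 16. The electrophile is then an electron-poor triflate next to the lactone carbonyl and the nucleophile a hindered phenol, the pairing that favours C–O reductive elimination.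

2. Step 4. Claisen-type folding or retro-Claisen cleavage of the chain may compete with the aldol closure, and the enol lactonisation may stall or be overtaken by ester hydrolysis and decarboxylation in hot acid. The fallback makes the two rings in separate operations; it sets out from 5 and returns at 9. The trianion of 5 (LiN(i-Pr)2, THF, 0 °C) is acetylated at its terminal carbon with N-methoxy-N-methylacetamide to methyl 3,5,7-trioxooctanoate F4, the parent substrate of this aldol, which carries no side-chain ketal. Aqueous KOH closes it to methyl 2,4-dihydroxy-6-methylbenzoate F5. Dimethyl sulfate and K2CO3 in acetone give methyl 2,4-dimethoxy-6-methylbenzoate F6. Lateral lithiation (LiN(i-Pr)2, 2 equiv, THF, −78 °C) and acylation with N-methoxy-N-methylhexanamide give methyl 2,4-dimethoxy-6-(2-oxoheptyl)benzoate F7. p-TsOH in refluxing toluene with removal of methanol closes the pyranone to 6,8-dimethoxy-3-pentylisocoumarin F8. BBr3 (CH2Cl2, −78 °C to rt) cleaves both methyl ethers to give 9.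

3. Step 9. The silyl triflate may promote reclosure of the keto ester to isocoumarin 11 with loss of the benzyl group faster than the ketone is ketalised. The fallback takes the ketal from the chain stage, so that the lactone is never formed on the ring A branch; it sets out from 6 and returns at 14. Compound 6 is carried through the base stage of step 4 only and worked up at pH 6, which gives 7 as an isolated compound. Benzylation (BnBr, K2CO3, DMF, 70 °C) gives methyl 2,4-bis(benzyloxy)-6-[(2-pentyl-1,3-dioxolan-2-yl)methyl]benzoate F9. Saponification of the hindered ester (KOH, aq. DMSO, 100 °C, then cold acidification to pH 4) gives 2,4-bis(benzyloxy)-6-[(2-pentyl-1,3-dioxolan-2-yl)methyl]benzoic acid F10. Alkylation of the carboxylate (BnBr, KHCO3, DMF, rt) gives 14.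

**Further compounds**

F1 | step 11 | benzyl 4,6-bis(benzyloxy)-2-[(2-pentyl-1,3-dioxolan-2-yl)methyl]-3-(4,4,5,5-tetramethyl-1,3,2-dioxaborolan-2-yl)benzoate | CCCCCC1(Cc2c(B3OC(C)(C)C(C)(C)O3)c(OCc3ccccc3)cc(OCc3ccccc3)c2C(=O)OCc2ccccc2)OCCO1
F2 | step 11 | benzyl 4,6-bis(benzyloxy)-3-hydroxy-2-[(2-pentyl-1,3-dioxolan-2-yl)methyl]benzoate | CCCCCC1(Cc2c(O)c(OCc3ccccc3)cc(OCc3ccccc3)c2C(=O)OCc2ccccc2)OCCO1
F3 | step 11 | 6-methoxy-1-oxo-3-pentyl-1H-isochromen-8-yl trifluoromethanesulfonate | CCCCCc1cc2cc(OC)cc(OS(=O)(=O)C(F)(F)F)c2c(=O)o1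
F4 | step 4 | methyl 3,5,7-trioxooctanoate | CC(=O)CC(=O)CC(=O)CC(=O)OC
F5 | step 4 | methyl 2,4-dihydroxy-6-methylbenzoate | Cc1cc(O)cc(O)c1C(=O)OC
F6 | step 4 | methyl 2,4-dimethoxy-6-methylbenzoate | COC(=O)c1c(C)cc(OC)cc1OC
F7 | step 4 | methyl 2,4-dimethoxy-6-(2-oxoheptyl)benzoate | CCCCCC(=O)Cc1cc(OC)cc(OC)c1C(=O)OC
F8 | step 4 | 6,8-dimethoxy-3-pentylisocoumarin | CCCCCc1cc2cc(OC)cc(OC)c2c(=O)o1
F9 | step 9 | methyl 2,4-bis(benzyloxy)-6-[(2-pentyl-1,3-dioxolan-2-yl)methyl]benzoate | CCCCCC1(Cc2cc(OCc3ccccc3)cc(OCc3ccccc3)c2C(=O)OC)OCCO1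
F10 | step 9 | 2,4-bis(benzyloxy)-6-[(2-pentyl-1,3-dioxolan-2-yl)methyl]benzoic acid | CCCCCC1(Cc2cc(OCc3ccccc3)cc(OCc3ccccc3)c2C(=O)O)OCCO1
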